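## Retrosynthetic overview

1. The target is (12E)-7β-acetoxylabda-12,14-diene-6β,8α-diol (5S,6S,7S,8S,9R,10S). The strategy rests on C10, the methyl-bearing quaternary carbon of the A/B ring fusion, which lies in ring B between C5 and C9. With ring B written as its 6,8-dione and ring A opened at C4–C5, C5 and C9 are equivalent CH2 groups and C10 is only prochiral.
2. The key disconnection is C4–C5. A chiral acid protonates the homoprenyl alkene of an achiral 5,5-disubstituted cyclohexane-1,3-dione, and one of the two enantiotopic α′-methylenes captures the C4 cation. The catalyst sets C10 and equilibration sets C5.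
3. Ring B is made first (dimedone-type annulation of a citral-derived methyl dienone with malonate) and ring A second (key step). A temporary γ-lactone (O8–C12) comes third and is opened again near the end.
4. Ring B is then decorated from its two carbonyls: C9–C11 by dianion alkylation, C8–CH3 by cuprate substitution of an enol lactone that only O8 can form, O7/O8 by α-face dihydroxylation, C7 by ketol epimerisation, and C6 by α-face hydride.
5. The side chain C12–C16 is built from the lactol by two Wittig reactions, and selective 7-O-acetylation comes last.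

Key step: step 4

Remark on numbering: labdane numbering is used for all bicyclic compounds. Ring A is C1–C5 and C10, ring B is C5–C10, C11–C16 is the side chain, C17 is the methyl on C8, and α is the face opposite the C10 methyl.

Assumption: the sense of induction of the chiral acid cannot be derived from a model. The route is written for the catalyst enantiomer, here called (S,S), that bonds C4 to the pro-R CH2C(=O) arm; the other enantiomer is equally accessible from the other BINOL.

## Route

Step 1
Reactants: 1 citral (commercial E/Z mixture); 2 methylmagnesium bromide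
Product: 3 4,8-dimethylnona-3,7-dien-2-ol (racemic; E/Z mixture)
Conditions: MeMgBr (1.1 equiv), THF, 0 °C; aq NH4Cl
Reagents that add atoms: methylmagnesium bromide, C[Mg]Br
Why: Grignard 1,2-addition to the enal is fast at 0 °C and leaves both alkenes untouched, and the racemic carbinol centre is erased in step 2.

Step 2
Reactants: 3 4,8-dimethylnona-3,7-dien-2-ol
Product: 4 4,8-dimethylnona-3,7-dien-2-one (E/Z mixture)
Conditions: activated MnO2 (excess), CH2Cl2, rt
Reagents that add atoms: none
Why: Allylic alcohol oxidation with MnO2 gives the methyl dienone without touching the isolated alkene, and the E/Z composition is irrelevant because the β-carbon becomes a prochiral quaternary centre.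

Step 3
Reactants: 4 4,8-dimethylnona-3,7-dien-2-one; 5 diethyl malonate
Product: 9 5-methyl-5-(4-methylpent-3-enyl)cyclohexane-1,3-dione, via Michael adduct 6 (not isolated), via cyclic keto ester 7 (not isolated), via keto acid 8 (not isolated)
Conditions: NaOEt (1.1 equiv), EtOH, reflux; then aq KOH, reflux; then 1 M HCl to pH 3, 70 °C
Reagents that add atoms: diethyl malonate, CCOC(=O)CC(=O)OCC
Why: This is the classical dimedone annulation (Michael addition to a β,β-disubstituted enone, Dieckmann-type Claisen closure, saponification, β-keto acid decarboxylation) applied to the homoprenyl analogue of mesityl oxide, acidification only to pH 3 leaves the trisubstituted alkene unprotonated so that no racemic cyclisation can start, and the product has a mirror plane through C7 and C10 and no stereocentre.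

Step 4
Reactants: 9 5-methyl-5-(4-methylpent-3-enyl)cyclohexane-1,3-dione
Product: 11 (4aR,8aS)-4a,8,8-trimethylhexahydronaphthalene-1,3(2H,4H)-dione (trans-fused 6,8-dione; 5α-H; 10β-CH3), via cis-fused dione 10 (not isolated)
Conditions: (S,S)-IDPi, HN[P(=NTf)(3,3′-Ar2-BINOL-ate)]2 with Ar = 3,5-(CF3)2C6H3 (5 mol %), (CF3)3COH, 0.02 M, 0 °C → rt; then 40 °C until the cis isomer is consumed
Reagents that add atoms: none
Why: Proposed new method: the acid, docked by hydrogen bonds on the enolised dione, protonates the side-chain alkene at its less substituted carbon C3, and the tertiary C4 cation is captured by C5 of the bis-enol C5=C6(OH)–C7=C8(OH), the neutral counterpart of a β-diketone dianion, in which the terminal carbon is the most nucleophilic one. The closest known reaction types are imidodiphosphorimidate-catalysed protonative cation–olefin cyclisations of unactivated alkenes, SnCl4-promoted cyclisations of β-dicarbonyl enols onto prenyl-type cations and γ-selective alkylations of 1,3-bis(silyloxy)dienes, but capture by the α′-carbon of a free 1,3-dione with discrimination of enantiotopic groups has not been shown. Ring A closes 6-endo with respect to the protonated C3=C4 bond and 6-(enolexo) with respect to the C5=C6 enol. C10 is controlled by the catalyst alone, whose chiral anion must guide the cation to the pro-R CH2C(=O) arm (C5) and away from its mirror-image twin (C9), whereas C5 is under substrate control: perpendicular attack on the enol should first give the cis-fused 10, which the same acid equilibrates through the C5=C6 enol to the trans-fused 11, favoured because the 6,8-dione has no ring-B hydrogen syn-axial to the C10 methyl. Site selectivity is secured by the tether, since C7 and both oxygens could only close bridged eight-membered rings, and the direction of protonation by the tertiary versus secondary cation. The step further needs alkene protonation to win over Prins-type attack of the alkene on the protonated carbonyl (bridged bicyclo[3.3.1]nonane), which the low electrophilicity of the delocalised hydroxy-enone cation, the non-nucleophilic ionising solvent and high dilution should provide.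

Step 5
Reactants: 11 trans-fused 6,8-dione; 12 tert-butyl bromoacetate
Product: 14 tert-butyl 2-(5,5,8a-trimethyl-2,4-dioxodecahydronaphthalen-1-yl)acetate (5α-H; 10β-CH3; C9 epimer mixture), via dilithium dianion 13 (not isolated)
Conditions: LiN(iPr)2 (2.3 equiv), THF/DMPU, −78 → 0 °C; 12 (1.0 equiv), −78 → −30 °C; 1 M HCl to pH 4
Reagents that add atoms: tert-butyl bromoacetate, CC(C)(C)OC(=O)CBr
Why: In this γ-alkylation of a cyclic β-diketone dianion the second deprotonation takes the accessible C9 methylene and not the C5 methine buried between two quaternary carbons, the more basic terminal carbanion reacts first with the reactive α-bromo ester, and attack anti to the axial C10 methyl should favour the axial 9α epimer, which is of no consequence because C9 is equilibrated in step 6.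

Step 6
Reactants: 14 C9-alkylated dione tert-butyl ester
Product: 16 6-oxo-13,14,15,16,17-pentanorlabd-7-en-12,8-olide (enol lactone O8–C12; 5α-H; 9α-H; 10β-CH3), via dione acid 15 (not isolated)
Conditions: CF3CO2H/CH2Cl2 (1:1), rt; then (CF3CO)2O (1.5 equiv), 0 °C → rt; evaporation, no aqueous work-up
Reagents that add atoms: none
Why: Acidolysis of the tert-butyl ester, acid-catalysed epimerisation α to the C8 carbonyl and O-acylation of the 1,3-dione enol by the mixed anhydride (enol lactonisation) run in one flask, only O8 can reach C12 in a five-membered ring so the O6/O8 question is settled by the tether, and only the equatorial 9β-CH2 lies near the C7=C8–O8 plane so the equilibrating epimers should drain into the 9α-H lactone and C9 is set under conformational control.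

Step 7
Reactants: 16 enol lactone; 17 methyllithium (used as Me2CuLi)
Product: 18 6-oxo-13,14,15,16-tetranorlabd-7-en-12-oic acid (5α-H; 9α-H; 10β-CH3)
Conditions: Me2CuLi (1.5 equiv, from CuI and MeLi), Et2O, −78 → −30 °C; 1 M HCl to pH 3
Reagents that add atoms: lithium dimethylcuprate, [Li+].C[Cu-]C (made from methyllithium 17, [Li]C)
Why: Addition–elimination of a lithium dialkylcuprate on a β-acyloxy enone (vinylogous anhydride) replaces C8–O by C8–CH3, methyl delivery anti to the C10 methyl turns the acyloxy group axial so that the enolate expels the carboxylate, the hindered β,β-disubstituted product enone should resist a second addition at low temperature, and the weakly basic reagent leaves C5 and C9 untouched.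

Step 8
Reactants: 18 enone acid
Product: 20 7α-hydroxy-6-oxosclareolide (7α-hydroxy-6-oxo-13,14,15,16-tetranorlabdan-12,8α-olide; 8β-CH3), via dihydroxy keto acid 19 (not isolated)
Conditions: OsO4 (5 mol %), NMO (1.5 equiv), citric acid (1 equiv), tBuOH/H2O, rt; aq Na2SO3; then camphorsulfonic acid (10 mol %), CH2Cl2, rt
Reagents that add atoms: osmium tetroxide, O=[Os](=O)(=O)=O; N-methylmorpholine N-oxide, C[N+]1([O-])CCOCC1; water, O
Why: Catalytic OsO4/NMO syn-dihydroxylation, run with citric acid as is usual for electron-poor alkenes, attacks the enone from the α face opposite the axial C10 methyl and the 9β side chain and so sets 8α-O/8β-CH3 (final) and 7α-OH (to be inverted), and the trans-diequatorial γ-hydroxy acid then closes under acid catalysis to the trans-fused γ-lactone that masks O8 and C12 together.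

Step 9
Reactants: 20 7α-hydroxy-6-oxosclareolide
Product: 21 7β-hydroxy-6-oxosclareolide
Conditions: DBU (0.3 equiv), degassed toluene, argon, rt → 40 °C
Reagents that add atoms: none
Why: Base-catalysed α-ketol epimerisation through the enediolate (Lobry de Bruyn–Alberda van Ekenstein type) should move the axial 7α-OH to the equatorial, carbonyl-hydrogen-bonded 7β position, the carbonyl should stay at C6 because it removes the hydrogen that would be syn-axial to three methyl groups, retro-aldol cleavage is blocked by the acylated O8, and E1cB loss of the equatorial C8–O bond is disfavoured because that bond lies near the nodal plane of the enolate.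

Step 10
Reactants: 21 7β-hydroxy-6-oxosclareolide
Product: 22 6β,7β-dihydroxysclareolide
Conditions: NaBH4, MeOH/THF, −20 → 0 °C
Reagents that add atoms: none
Why: Under steric approach control in this borohydride reduction the β face of C6 is screened by the axial methyls on C4, C8 and C10, so hydride enters from the α face and gives the axial 6β-alcohol cis to the 7β-OH, while the γ-lactone is inert at this temperature.

Step 11
Reactants: 22 6β,7β-dihydroxysclareolide
Product: 23 8α,12-epoxy-13,14,15,16-tetranorlabdane-6β,7β,12-triol (lactol; C12 anomer mixture)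
Conditions: iBu2AlH (3.5 equiv), CH2Cl2, −78 °C; aq potassium sodium tartrate
Reagents that add atoms: none
Why: Partial reduction of a γ-lactone with iBu2AlH stops at the tetrahedral aluminium hemiacetal at −78 °C, two further equivalents are consumed by the free hydroxyls, and the anomeric mixture at C12 is of no consequence.

Step 12
Reactants: 23 lactol; 24 2-(triphenylphosphoranylidene)propanal
Product: 26 (12E)-6β,7β,8α-trihydroxy-15-norlabd-12-en-14-al, via open hydroxy aldehyde 25 (not isolated)
Conditions: 24 (1.5 equiv), toluene, 90 °C
Reagents that add atoms: 2-(triphenylphosphoranylidene)propanal, CC(C=O)=P(c1ccccc1)(c1ccccc1)c1ccccc1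
Why: Wittig olefination of the lactol through its open aldehyde tautomer with a stabilised α-methyl formyl ylide sets the (E) geometry of C12=C13, tolerates free hydroxyls, and stops after one homologation because the product enal is much less electrophilic than the saturated aldehyde.

Step 13
Reactants: 26 trihydroxy enal; 27 methyltriphenylphosphonium bromide
Product: 28 (12E)-labda-12,14-diene-6β,7β,8α-triol
Conditions: Ph3PCH3Br (6 equiv), n-BuLi (5.5 equiv), THF, 0 °C; add 26, −78 → 0 °C; aq NH4Cl
Reagents that add atoms: methylenetriphenylphosphorane, C=P(c1ccccc1)(c1ccccc1)c1ccccc1 (made from 27)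
Why: Wittig methylenation with excess non-stabilised ylide (three equivalents serve as base for the hydroxyls) should be faster at low temperature than oxa-Michael addition of the hindered tertiary lithium alkoxide and completes the diene without touching the C12=C13 geometry.

Step 14
Reactants: 28 diene triol; 29 acetic anhydride
Product: 30 (12E)-7β-acetoxylabda-12,14-diene-6β,8α-diol (target)
Conditions: Ac2O (1.3 equiv), pyridine, 0 °C → rt
Reagents that add atoms: acetic anhydride, CC(=O)OC(C)=O
Why: In this sterically differentiated acylation without DMAP only the equatorial secondary 7β-OH should react, because the 6β-OH is axial beneath three syn-axial methyl groups and the 8α-OH is tertiary, and the basic medium protects the acid-sensitive hydroxy diene.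

## Compound list

1 | citral (E/Z mixture) | CC(C)=CCCC(C)=CC=O | starting material
2 | methylmagnesium bromide | C[Mg]Br | starting material
3 | 4,8-dimethylnona-3,7-dien-2-ol (racemic, E/Z) | CC(C)=CCCC(C)=CC(C)O | intermediate
4 | 4,8-dimethylnona-3,7-dien-2-one (E/Z) | CC(C)=CCCC(C)=CC(C)=O | intermediate
5 | diethyl malonate | CCOC(=O)CC(=O)OCC | starting material
6 | diethyl 2-(4,8-dimethyl-2-oxonon-7-en-4-yl)malonate (racemic, not isolated) | CCOC(=O)C(C(=O)OCC)C(C)(CC(C)=O)CCC=C(C)C | intermediate
7 | ethyl 2-methyl-2-(4-methylpent-3-enyl)-4,6-dioxocyclohexane-1-carboxylate (racemic diastereomers, not isolated) | CCOC(=O)C1C(=O)CC(=O)CC1(C)CCC=C(C)C | intermediate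
8 | 2-methyl-2-(4-methylpent-3-enyl)-4,6-dioxocyclohexane-1-carboxylic acid (not isolated) | OC(=O)C1C(=O)CC(=O)CC1(C)CCC=C(C)C | intermediate
9 | 5-methyl-5-(4-methylpent-3-enyl)cyclohexane-1,3-dione (achiral, prochiral at C10) | CC(C)=CCCC1(C)CC(=O)CC(=O)C1 | intermediate
10 | (4aR,8aR)-4a,8,8-trimethylhexahydronaphthalene-1,3(2H,4H)-dione (cis-fused, not isolated) | C1C(=O)CC(=O)[C@@H]2C(C)(C)CCC[C@@]21C | intermediate
11 | (4aR,8aS)-4a,8,8-trimethylhexahydronaphthalene-1,3(2H,4H)-dione (trans-fused) | C1C(=O)CC(=O)[C@H]2C(C)(C)CCC[C@@]21C | intermediate
12 | tert-butyl bromoacetate | CC(C)(C)OC(=O)CBr | starting material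
13 | dilithium 6,8-dienediolate of 11 (C9=C8, C7=C6; not isolated) | C1=C(O[Li])C=C(O[Li])[C@H]2C(C)(C)CCC[C@@]21C | intermediate
14 | tert-butyl 2-(5,5,8a-trimethyl-2,4-dioxodecahydronaphthalen-1-yl)acetate (C9 left open: epimer mixture) | CC(C)(C)OC(=O)CC1C(=O)CC(=O)[C@H]2C(C)(C)CCC[C@@]21C | intermediate
15 | 2-(5,5,8a-trimethyl-2,4-dioxodecahydronaphthalen-1-yl)acetic acid (C9 epimers in equilibrium, 9β-CH2 shown; not isolated) | OC(=O)C[C@H]1C(=O)CC(=O)[C@H]2C(C)(C)CCC[C@@]21C | intermediate
16 | 6-oxo-13,14,15,16,17-pentanorlabd-7-en-12,8-olide (enol lactone) | O=C3C[C@H]1C(O3)=CC(=O)[C@H]2C(C)(C)CCC[C@@]21C | intermediate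
17 | methyllithium | [Li]C | starting material
18 | 6-oxo-13,14,15,16-tetranorlabd-7-en-12-oic acid | OC(=O)C[C@H]1C(C)=CC(=O)[C@H]2C(C)(C)CCC[C@@]21C | intermediate
19 | 7α,8α-dihydroxy-6-oxo-13,14,15,16-tetranorlabdan-12-oic acid (not isolated) | OC(=O)C[C@H]1[C@](C)(O)[C@H](O)C(=O)[C@H]2C(C)(C)CCC[C@@]21C | intermediate
20 | 7α-hydroxy-6-oxosclareolide | O=C3C[C@H]1[C@](C)(O3)[C@H](O)C(=O)[C@H]2C(C)(C)CCC[C@@]21C | intermediate
21 | 7β-hydroxy-6-oxosclareolide | O=C3C[C@H]1[C@](C)(O3)[C@@H](O)C(=O)[C@H]2C(C)(C)CCC[C@@]21C | intermediate
22 | 6β,7β-dihydroxysclareolide | O=C3C[C@H]1[C@](C)(O3)[C@@H](O)[C@@H](O)[C@H]2C(C)(C)CCC[C@@]21C | intermediate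
23 | 8α,12-epoxy-13,14,15,16-tetranorlabdane-6β,7β,12-triol (lactol, C12 anomers) | OC3C[C@H]1[C@](C)(O3)[C@@H](O)[C@@H](O)[C@H]2C(C)(C)CCC[C@@]21C | intermediate
24 | 2-(triphenylphosphoranylidene)propanal | CC(C=O)=P(c1ccccc1)(c1ccccc1)c1ccccc1 | starting material
25 | 6β,7β,8α-trihydroxy-13,14,15,16-tetranorlabdan-12-al (open form of 23, not isolated) | O=CC[C@H]1[C@](C)(O)[C@@H](O)[C@@H](O)[C@H]2C(C)(C)CCC[C@@]21C | intermediate
26 | (12E)-6β,7β,8α-trihydroxy-15-norlabd-12-en-14-al | O=C/C(C)=C/C[C@H]1[C@](C)(O)[C@@H](O)[C@@H](O)[C@H]2C(C)(C)CCC[C@@]21C | intermediate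
27 | methyltriphenylphosphonium bromide | C[P+](c1ccccc1)(c1ccccc1)c1ccccc1.[Br-] | starting material
28 | (12E)-labda-12,14-diene-6β,7β,8α-triol | C=C/C(C)=C/C[C@H]1[C@](C)(O)[C@@H](O)[C@@H](O)[C@H]2C(C)(C)CCC[C@@]21C | intermediate
29 | acetic anhydride | CC(=O)OC(C)=O | starting material
30 | (12E)-7β-acetoxylabda-12,14-diene-6β,8α-diol | C=C/C(C)=C/C[C@H]1[C@](C)(O)[C@@H](OC(C)=O)[C@@H](O)[C@H]2C(C)(C)CCC[C@@]21C | target

## Step count and risks

Total step count: 14. Longest linear sequence: 14 steps, from citral 1 to 30.

**1. Step 4 (key step).**
- The basic dione may tie up the acid so that the alkene is never protonated.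
- The alkene may add to the activated carbonyl instead.
- The two enantiotopic arms may be poorly discriminated.
- The cis-to-trans equilibration at C5 may stall.

The fallback runs from 9 back to 11 and uses resolution through a chiral enol ether plus Lewis-acid tert-alkylation, all known reaction types. Condensation of 9 with (−)-menthol (cat TsOH, toluene, water separator) turns the two enantiotopic carbonyls into two diastereomeric vinylogous esters. These are the wanted (−)-menthyl enol ether F1, in which the pro-R arm is the CH2 next to the remaining ketone, and its C10 epimer F2. They are separated by crystallisation or chromatography, and F2 is hydrolysed back to achiral 9 and recycled. Dry HCl in CH2Cl2 at −20 °C adds to the trisubstituted alkene of F1 to give the tertiary chloride F3. LiN(iPr)2 and then Me3SiCl at −78 °C give, by kinetic α′-deprotonation as in Stork–Danheiser chemistry, the cross-conjugated silyl dienol ether F4. TiCl4 in CH2Cl2 at −78 °C ionises the chloride, and the silyl enol ether carbon C5 closes ring A (α-tert-alkylation of a silyl enol ether) to the bicyclic menthyl vinylogous ester F5. Finally 2 M HCl in THF at 50 °C removes menthol, equilibrates C5 and returns 11.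

**2. Step 6.**
- Equilibration at C9 may be incomplete under acid.
- The enol double bond may migrate into the butenolide positions.

The fallback runs from 14 back to 18. It replaces the enol lactone and the cuprate by base equilibration of an ordinary ketone α-centre and a Stork–Danheiser transposition. O-Methylation of 14 (Me3SiCHN2, toluene/MeOH) gives the 6-methoxy-7-en-8-one F6 and its regioisomer, the 8-methoxy-7-en-6-one F7. F7 is separated, hydrolysed to 14 with dilute acid and recycled. In F6, C9 is a normal ketone α-carbon, and cat KOtBu in tBuOH equilibrates it to the equatorial 9β epimer. MeLi/CeCl3 in THF at −78 °C adds to the C8 carbonyl to give the tertiary carbinol F8. On work-up with 1 M HCl at 0 °C this loses methanol and water and gives the transposed enone tert-butyl ester F9. CF3CO2H in CH2Cl2 then gives 18.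

**3. Step 9.**
- Removal of the equatorial 7β-hydrogen may be slow.
- The ketol may transpose.
- The enediolate may be oxidised by air.
- The lactone oxygen may be lost by β-elimination.
- The equilibrium position may be unfavourable.

The fallback runs from 20 back to 22 and inverts C7 by oxidation and reduction instead of equilibration. NaBH4 in MeOH at 0 °C reduces C6 of 20 from the α face to the trans-diaxial 6β,7α-dihydroxysclareolide F10. One equivalent of Dess–Martin periodinane (NaHCO3, CH2Cl2, 0 °C) should oxidise only the accessible 7α-OH and spare the 6β-OH, which is shielded by three syn-axial methyls, to give 6β-hydroxy-7-oxosclareolide F11. NaBH4 then delivers hydride axially from the α face of C7 and gives the equatorial 7β-alcohol 22.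

## Further compounds

F1 | step 4 | (−)-menthyl vinylogous ester of 9, 3-menthyloxy-5-methyl-5-(4-methylpent-3-enyl)cyclohex-2-enone, C10 as in 11 | C1C(O[C@@H]3C[C@H](C)CC[C@H]3C(C)C)=CC(=O)C[C@]1(C)CCC=C(C)C
F2 | step 4 | C10 epimer of F1 (recycled) | C1C(O[C@@H]3C[C@H](C)CC[C@H]3C(C)C)=CC(=O)C[C@@]1(C)CCC=C(C)C
F3 | step 4 | tertiary chloride, 5-(4-chloro-4-methylpentyl) analogue of F1 | C1C(O[C@@H]3C[C@H](C)CC[C@H]3C(C)C)=CC(=O)C[C@]1(C)CCCC(C)(C)Cl
F4 | step 4 | cross-conjugated trimethylsilyl dienol ether of F3 (C5=C6–OSiMe3, C7=C8–O-menthyl) | C1C(O[C@@H]3C[C@H](C)CC[C@H]3C(C)C)=CC(O[Si](C)(C)C)=C[C@]1(C)CCCC(C)(C)Cl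
F5 | step 4 | bicyclic 8-menthyloxy-7-en-6-one (C5 left open, equilibrated on hydrolysis) | C1C(O[C@@H]3C[C@H](C)CC[C@H]3C(C)C)=CC(=O)C2C(C)(C)CCC[C@@]21C
F6 | step 6 | tert-butyl ester, 6-methoxy-7-en-8-one, 9β-CH2 after equilibration | CC(C)(C)OC(=O)C[C@H]1C(=O)C=C(OC)[C@H]2C(C)(C)CCC[C@@]21C
F7 | step 6 | tert-butyl ester, 8-methoxy-7-en-6-one regioisomer (C9 epimers, recycled) | CC(C)(C)OC(=O)CC1C(OC)=CC(=O)[C@H]2C(C)(C)CCC[C@@]21C
F8 | step 6 | tert-butyl ester, 8-hydroxy-8-methyl-6-methoxy-6-ene (C8 left open) | CC(C)(C)OC(=O)C[C@H]1C(C)(O)C=C(OC)[C@H]2C(C)(C)CCC[C@@]21C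
F9 | step 6 | tert-butyl 6-oxo-13,14,15,16-tetranorlabd-7-en-12-oate | CC(C)(C)OC(=O)C[C@H]1C(C)=CC(=O)[C@H]2C(C)(C)CCC[C@@]21C
F10 | step 9 | 6β,7α-dihydroxysclareolide | O=C3C[C@H]1[C@](C)(O3)[C@H](O)[C@@H](O)[C@H]2C(C)(C)CCC[C@@]21C
F11 | step 9 | 6β-hydroxy-7-oxosclareolide | O=C3C[C@H]1[C@](C)(O3)C(=O)[C@@H](O)[C@H]2C(C)(C)CCC[C@@]21C
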